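**Assumptions.** Flavan numbering is used throughout: O1, C2, C3, C4, C4a, C5–C8, C8a; ring A is the benzo ring, ring C the pyran, ring B the catechol ring. The target is the 2,3-cis (2R,3R) ester, i.e. (−)-epicatechin 3-O-vanillate. The ProPhenol enantiomer in step 4 is named by analogy with α-hydroxyacetophenone donors; if the first run shows the opposite sense at C2, the antipodal ligand (also commercial) is used. Compounds 1, 3, 7 and 10 are taken as purchasable.

## Retrosynthetic overview

1. The final hydrogenation of a C3=C4 enol ester (flav-3-en-3-yl vanillate) from the face anti to the C2 aryl sets C3 cis to C2 and removes all five benzyl groups.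
2. The enol ester comes from a 3-acyloxychroman-4-one by C4 reduction and dehydration, so the C3 configuration of every earlier intermediate is irrelevant and converges.
3. Ring C is the only ring formed (rings A and B are bought). It is closed in one flask from an A-ring α-hydroxy ketone and the B-ring aldehyde: C2–C3 by a catalytic asymmetric aldol that sets C2, then O1–C8a by SNAr of the new C2 alkoxide.
4. Enabling feature: C4 of ring C is carried as a ketone between C3 and the ring-A carbon C4a. It makes C3–H enolisable, and, being ortho to C8a, it turns the C8a–F bond into an SNAr site; the ring-A oxygens at C5 and C7 are meta to C8a and do not deactivate it.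

Key step: step 4

## Route

Step 1
Reactants: 1 5-fluorobenzene-1,3-diol
Product: 2 1,3-bis(benzyloxy)-5-fluorobenzene
Conditions: BnBr (2.2 equiv), K2CO3, DMF, 60 °C
Reagents that add atoms: benzyl bromide, BrCc1ccccc1
Why: Williamson ether synthesis on both phenols; the aryl fluoride is not activated and stays, and no stereocentre is involved.

Step 2
Reactants: 2 1,3-bis(benzyloxy)-5-fluorobenzene; 3 acetoxyacetic acid
Product: 5 2-[2,4-bis(benzyloxy)-6-fluorophenyl]-2-oxoethyl acetate, via acetoxyacetyl trifluoroacetate 4 (not isolated)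
Conditions: TFAA (2 equiv), 85% H3PO4 (cat.), CH2Cl2, 0 → 25 °C
Reagents that add atoms: none
Why: Metal-free Friedel–Crafts acylation through the mixed trifluoroacetic anhydride, expected at the ring carbon para to one benzyloxy group and ortho to the other that is flanked by fluorine (the site between the two benzyloxy groups is more hindered); the absence of a chelating Lewis acid spares the benzyl ethers.

Step 3
Reactants: 5 2-[2,4-bis(benzyloxy)-6-fluorophenyl]-2-oxoethyl acetate
Product: 6 1-[2,4-bis(benzyloxy)-6-fluorophenyl]-2-hydroxyethan-1-one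
Conditions: HCl (cat., from AcCl), MeOH–THF, 25 °C
Reagents that add atoms: none
Why: Acid-catalysed transesterification of the primary acetate with methanol; acid is chosen over alkoxide so that the activated C–F bond is not displaced, and the benzyl ethers are stable to dilute HCl.

Step 4
Reactants: 6 1-[2,4-bis(benzyloxy)-6-fluorophenyl]-2-hydroxyethan-1-one; 7 3,4-bis(benzyloxy)benzaldehyde
Product: 9 (2R,3S)-5,7-bis(benzyloxy)-2-[3,4-bis(benzyloxy)phenyl]-3-hydroxy-2,3-dihydro-4H-chromen-4-one, via syn-aldol diol 8 (not isolated)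
Conditions: 6 (1.3 equiv), (S,S)-ProPhenol (10 mol %), Et2Zn (20 mol %), 4 Å MS, THF, −35 °C; then KHMDS (2.6 equiv), −78 → 0 °C; aq NH4Cl
Reagents that add atoms: none
Why: The dinuclear zinc–ProPhenol complex binds 6 as a chelated zinc enediolate and adds its C3 carbon to one face of the zinc-bound aldehyde 7, which forms C2–C3 and sets C2 as R; double deprotonation of diol 8 then lets the C2 alkoxide O1 add to C8a and expel fluoride through a Meisenheimer adduct stabilised by the ortho C4 carbonyl, which forms O1–C8a. The closest known reaction types are the zinc–ProPhenol direct aldol of α-hydroxyacetophenones and the alkoxide SNAr closure of 2-fluoroaryl ketones to chroman-4-ones. Ring C closes by a six-membered addition–elimination at C8a, formally a 6-endo-trig conjugate addition to the C8a=C4a–C4=O unit followed by loss of fluoride. C2 is controlled by the chiral catalyst and is not touched by the ring closure, because the substitution occurs at the aryl carbon and not at C2; the syn C3 centre formed with it is expected to give the 2,3-cis ketone, but its configuration is not needed later. The step needs O1 and not O3 to attack C8a, and ring closure to outrun retro-aldol cleavage: closure through O3 would be a disfavoured 5-endo-trig addition that twists the C4 carbonyl out of conjugation with ring A, and with O3 also deprotonated a retro-aldol cleavage or C3–H removal would have to create an enediolate dianion. The C5 and C7 benzyloxy groups are meta to C8a and leave it electrophilic.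

Step 5
Reactants: 9 (2R,3S)-5,7-bis(benzyloxy)-2-[3,4-bis(benzyloxy)phenyl]-3-hydroxy-2,3-dihydro-4H-chromen-4-one; 10 4-(benzyloxy)-3-methoxybenzoic acid
Product: 11 (2R,3S)-5,7-bis(benzyloxy)-2-[3,4-bis(benzyloxy)phenyl]-4-oxo-3,4-dihydro-2H-chromen-3-yl 4-(benzyloxy)-3-methoxybenzoate
Conditions: EDC·HCl (1.5 equiv), DMAP (0.2 equiv), CH2Cl2, 0 → 25 °C
Reagents that add atoms: none
Why: Steglich esterification of the only free hydroxyl; no stereocentre is formed, and any epimerisation at C3 is harmless because C3 is reset in step 8.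

Step 6
Reactants: 11 (2R,3S)-5,7-bis(benzyloxy)-2-[3,4-bis(benzyloxy)phenyl]-4-oxo-3,4-dihydro-2H-chromen-3-yl 4-(benzyloxy)-3-methoxybenzoate
Product: 12 (2R)-5,7-bis(benzyloxy)-2-[3,4-bis(benzyloxy)phenyl]-4-hydroxy-3,4-dihydro-2H-chromen-3-yl 4-(benzyloxy)-3-methoxybenzoate (mixture at C3 and C4)
Conditions: NaBH4, CeCl3·7H2O, MeOH–THF, −40 °C
Reagents that add atoms: none
Why: Luche reduction takes the aryl ketone in preference to the ester, and the cold, weakly acidic cerium medium is chosen to suppress O3→O4 acyl shift; the new C4 carbinol forms without control and is erased in step 7.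

Step 7
Reactants: 12 (2R)-5,7-bis(benzyloxy)-2-[3,4-bis(benzyloxy)phenyl]-4-hydroxy-3,4-dihydro-2H-chromen-3-yl 4-(benzyloxy)-3-methoxybenzoate
Product: 14 (2R)-5,7-bis(benzyloxy)-2-[3,4-bis(benzyloxy)phenyl]-2H-chromen-3-yl 4-(benzyloxy)-3-methoxybenzoate, via C4 mesylate 13 (not isolated)
Conditions: MsCl (1.5 equiv), Et3N (4 equiv), CH2Cl2, −20 → 25 °C
Reagents that add atoms: none
Why: Mesylation (sulfene pathway) followed by E1-type loss of the C4 mesylate, whose cation is stabilised by O1 and the C5/C7 benzyloxy groups, and removal of the only β-hydrogen (C3–H) by the amine should give the conjugated enol ester; C3 and C4 become sp2 and C2 is untouched.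

Step 8
Reactants: 14 (2R)-5,7-bis(benzyloxy)-2-[3,4-bis(benzyloxy)phenyl]-2H-chromen-3-yl 4-(benzyloxy)-3-methoxybenzoate
Product: 15 (2R,3R)-2-(3,4-dihydroxyphenyl)-5,7-dihydroxy-3,4-dihydro-2H-chromen-3-yl 4-hydroxy-3-methoxybenzoate
Conditions: H2 (1 atm), 20% Pd(OH)2/C, EtOAc–MeOH, 25 °C
Reagents that add atoms: none
Why: Heterogeneous syn-hydrogenation of the C3=C4 enol ester should occur anti to the C2 aryl (held pseudoaxial by allylic strain with the C3 acyloxy group), which places O3 cis to the aryl and sets C3 as R; the same conditions hydrogenolyse the five benzyl ethers while the aryl ester, the methyl ether and the cyclic C2–O1 bond are expected to survive, as in debenzylations of catechin esters.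

## Compound list

1 | 5-fluorobenzene-1,3-diol | Oc1cc(O)cc(F)c1 | starting material
2 | 1,3-bis(benzyloxy)-5-fluorobenzene | Fc1cc(OCc2ccccc2)cc(OCc2ccccc2)c1 | intermediate
3 | acetoxyacetic acid | CC(=O)OCC(=O)O | starting material
4 | acetoxyacetyl trifluoroacetate (mixed anhydride) | CC(=O)OCC(=O)OC(=O)C(F)(F)F | intermediate (not isolated)
5 | 2-[2,4-bis(benzyloxy)-6-fluorophenyl]-2-oxoethyl acetate | CC(=O)OCC(=O)c1c(F)cc(OCc2ccccc2)cc1OCc1ccccc1 | intermediate
6 | 1-[2,4-bis(benzyloxy)-6-fluorophenyl]-2-hydroxyethan-1-one | OCC(=O)c1c(F)cc(OCc2ccccc2)cc1OCc1ccccc1 | intermediate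
7 | 3,4-bis(benzyloxy)benzaldehyde | O=Cc1ccc(OCc2ccccc2)c(OCc2ccccc2)c1 | starting material
8 | (2S,3R)-1-[2,4-bis(benzyloxy)-6-fluorophenyl]-3-[3,4-bis(benzyloxy)phenyl]-2,3-dihydroxypropan-1-one (syn-aldol diol) | O=C(c1c(F)cc(OCc2ccccc2)cc1OCc1ccccc1)[C@@H](O)[C@H](O)c1ccc(OCc2ccccc2)c(OCc2ccccc2)c1 | intermediate (not isolated)
9 | (2R,3S)-5,7-bis(benzyloxy)-2-[3,4-bis(benzyloxy)phenyl]-3-hydroxy-2,3-dihydro-4H-chromen-4-one (2,3-cis drawn; the C3 epimer is equally serviceable) | O[C@@H]1C(=O)c2c(OCc3ccccc3)cc(OCc3ccccc3)cc2O[C@@H]1c1ccc(OCc2ccccc2)c(OCc2ccccc2)c1 | intermediate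
10 | 4-(benzyloxy)-3-methoxybenzoic acid | COc1cc(C(=O)O)ccc1OCc1ccccc1 | starting material
11 | (2R,3S)-5,7-bis(benzyloxy)-2-[3,4-bis(benzyloxy)phenyl]-4-oxo-3,4-dihydro-2H-chromen-3-yl 4-(benzyloxy)-3-methoxybenzoate (2,3-cis drawn; the C3 epimer is equally serviceable) | COc1cc(C(=O)O[C@@H]2C(=O)c3c(OCc4ccccc4)cc(OCc4ccccc4)cc3O[C@@H]2c2ccc(OCc3ccccc3)c(OCc3ccccc3)c2)ccc1OCc1ccccc1 | intermediate
12 | (2R)-5,7-bis(benzyloxy)-2-[3,4-bis(benzyloxy)phenyl]-4-hydroxy-3,4-dihydro-2H-chromen-3-yl 4-(benzyloxy)-3-methoxybenzoate (mixture at C3 and C4) | COc1cc(C(=O)OC2C(O)c3c(OCc4ccccc4)cc(OCc4ccccc4)cc3O[C@@H]2c2ccc(OCc3ccccc3)c(OCc3ccccc3)c2)ccc1OCc1ccccc1 | intermediate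
13 | (2R)-5,7-bis(benzyloxy)-2-[3,4-bis(benzyloxy)phenyl]-4-(methanesulfonyloxy)-3,4-dihydro-2H-chromen-3-yl 4-(benzyloxy)-3-methoxybenzoate (mixture at C3 and C4) | COc1cc(C(=O)OC2C(OS(C)(=O)=O)c3c(OCc4ccccc4)cc(OCc4ccccc4)cc3O[C@@H]2c2ccc(OCc3ccccc3)c(OCc3ccccc3)c2)ccc1OCc1ccccc1 | intermediate (not isolated)
14 | (2R)-5,7-bis(benzyloxy)-2-[3,4-bis(benzyloxy)phenyl]-2H-chromen-3-yl 4-(benzyloxy)-3-methoxybenzoate | COc1cc(C(=O)OC2=Cc3c(OCc4ccccc4)cc(OCc4ccccc4)cc3O[C@@H]2c2ccc(OCc3ccccc3)c(OCc3ccccc3)c2)ccc1OCc1ccccc1 | intermediate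
15 | (2R,3R)-2-(3,4-dihydroxyphenyl)-5,7-dihydroxy-3,4-dihydro-2H-chromen-3-yl 4-hydroxy-3-methoxybenzoate | COc1cc(C(=O)O[C@@H]2Cc3c(O)cc(O)cc3O[C@@H]2c2ccc(O)c(O)c2)ccc1O | target

## Step count and risks

Total steps: 8. Longest linear sequence: 8 steps (1 → 2 → 5 → 6 → 9 → 11 → 12 → 14 → 15).

**Step 4.** The C2 configuration may erode through retro-aldol equilibration of the alkoxide before ring closure, and the aldol addition to the electron-rich aldehyde may stall. The fallback gives up catalyst control in the union and resolves at the ketone reduction. It sets out from 6 and 7: K2CO3 in DMF at 25 °C (aldol and SNAr under thermodynamic control) should give racemic trans-5,7-bis(benzyloxy)-2-[3,4-bis(benzyloxy)phenyl]-3-hydroxy-2,3-dihydro-4H-chromen-4-one F1. Steglich esterification with 10 then gives the racemic trans 3-O-[4-(benzyloxy)-3-methoxybenzoyl] ester F2. A Noyori–Ikariya asymmetric transfer hydrogenation run as a kinetic resolution of the flavanone (RuCl(p-cymene)(TsDPEN), HCO2H–Et3N), with the catalyst enantiomer that consumes the 2R ketone, reduces that enantiomer to 12, where the route is rejoined; the unreacted 2S ketone is separated. The price is that at most half of the material is used.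

**Step 8.** Hydrogen may be delivered to both faces of the enol ester, the double bond may migrate on palladium into the C2=C3 position with loss of the C2 configuration, or the enol C–O bond may be hydrogenolysed. The fallback sets the cis relationship by hydride delivery and sets out from 9. NaBH4 gives (2R)-5,7-bis(benzyloxy)-2-[3,4-bis(benzyloxy)phenyl]chromane-3,4-diol F3, and ionic deoxygenation of its benzylic C4 hydroxyl (Et3SiH, TFA, CH2Cl2) gives (2R)-5,7-bis(benzyloxy)-2-[3,4-bis(benzyloxy)phenyl]chroman-3-ol F4 as a C3 mixture. Dess–Martin oxidation gives (2R)-5,7-bis(benzyloxy)-2-[3,4-bis(benzyloxy)phenyl]chroman-3-one F5. L-Selectride in THF at −78 °C, attacking anti to the C2 aryl, should give 5,7,3',4'-tetra-O-benzyl-(−)-epicatechin F6. Steglich esterification with 10 gives (2R,3R)-5,7-bis(benzyloxy)-2-[3,4-bis(benzyloxy)phenyl]chroman-3-yl 4-(benzyloxy)-3-methoxybenzoate F7, and hydrogenolysis (H2, Pd(OH)2/C) returns to the route at 15.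

**Step 7.** The C4 cation may be captured by ring A of a second molecule, or the acyl group may shift from O3 to O4 before ionisation. The fallback avoids the alcohol and its cation and sets out from 11. Tf2O with 2,6-di-tert-butyl-4-methylpyridine in CH2Cl2 should give (2R)-5,7-bis(benzyloxy)-2-[3,4-bis(benzyloxy)phenyl]-4-(trifluoromethanesulfonyloxy)-2H-chromen-3-yl 4-(benzyloxy)-3-methoxybenzoate F8. Palladium-catalysed formate reduction of the vinyl triflate (Pd(OAc)2, PPh3, HCO2H, Bu3N, DMF, 60 °C) then gives 14, where the route is rejoined.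

## Further compounds

F1 | step 4 | racemic trans-5,7-bis(benzyloxy)-2-[3,4-bis(benzyloxy)phenyl]-3-hydroxy-2,3-dihydro-4H-chromen-4-one (one enantiomer drawn) | O[C@H]1C(=O)c2c(OCc3ccccc3)cc(OCc3ccccc3)cc2O[C@@H]1c1ccc(OCc2ccccc2)c(OCc2ccccc2)c1
F2 | step 4 | racemic trans-5,7-bis(benzyloxy)-2-[3,4-bis(benzyloxy)phenyl]-4-oxo-3,4-dihydro-2H-chromen-3-yl 4-(benzyloxy)-3-methoxybenzoate (one enantiomer drawn) | COc1cc(C(=O)O[C@H]2C(=O)c3c(OCc4ccccc4)cc(OCc4ccccc4)cc3O[C@@H]2c2ccc(OCc3ccccc3)c(OCc3ccccc3)c2)ccc1OCc1ccccc1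
F3 | step 8 | (2R)-5,7-bis(benzyloxy)-2-[3,4-bis(benzyloxy)phenyl]chromane-3,4-diol (mixture at C3 and C4) | OC1C(O)c2c(OCc3ccccc3)cc(OCc3ccccc3)cc2O[C@@H]1c1ccc(OCc2ccccc2)c(OCc2ccccc2)c1
F4 | step 8 | (2R)-5,7-bis(benzyloxy)-2-[3,4-bis(benzyloxy)phenyl]chroman-3-ol (mixture at C3) | OC1Cc2c(OCc3ccccc3)cc(OCc3ccccc3)cc2O[C@@H]1c1ccc(OCc2ccccc2)c(OCc2ccccc2)c1
F5 | step 8 | (2R)-5,7-bis(benzyloxy)-2-[3,4-bis(benzyloxy)phenyl]chroman-3-one | O=C1Cc2c(OCc3ccccc3)cc(OCc3ccccc3)cc2O[C@@H]1c1ccc(OCc2ccccc2)c(OCc2ccccc2)c1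
F6 | step 8 | (2R,3R)-5,7-bis(benzyloxy)-2-[3,4-bis(benzyloxy)phenyl]chroman-3-ol (tetra-O-benzyl-(−)-epicatechin) | O[C@@H]1Cc2c(OCc3ccccc3)cc(OCc3ccccc3)cc2O[C@@H]1c1ccc(OCc2ccccc2)c(OCc2ccccc2)c1
F7 | step 8 | (2R,3R)-5,7-bis(benzyloxy)-2-[3,4-bis(benzyloxy)phenyl]chroman-3-yl 4-(benzyloxy)-3-methoxybenzoate | COc1cc(C(=O)O[C@@H]2Cc3c(OCc4ccccc4)cc(OCc4ccccc4)cc3O[C@@H]2c2ccc(OCc3ccccc3)c(OCc3ccccc3)c2)ccc1OCc1ccccc1
F8 | step 7 | (2R)-5,7-bis(benzyloxy)-2-[3,4-bis(benzyloxy)phenyl]-4-(trifluoromethanesulfonyloxy)-2H-chromen-3-yl 4-(benzyloxy)-3-methoxybenzoate | COc1cc(C(=O)OC2=C(OS(=O)(=O)C(F)(F)F)c3c(OCc4ccccc4)cc(OCc4ccccc4)cc3O[C@@H]2c2ccc(OCc3ccccc3)c(OCc3ccccc3)c2)ccc1OCc1ccccc1
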